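**Retrosynthetic overview**

1. The coumarin is bought intact as isofraxidin; in the cyclohexane the C5=C(CH3)2 unit is traced back to an enol triflate plus a methyl group, and the C6 side chain to a conjugate addition on a ring enone (C5=C6, acetyl on C5).
2. Key disconnection: the C4–C5 bond of that ring enone, made by a phosphine-mediated intramolecular Morita–Baylis–Hillman alkylation of an acyclic ω-bromo enone; this closes the cyclohexane, the only ring built that stays in the target.
3. Enabling feature: C5 (the ring carbon of the exocyclic C=C(CH3)2) sits next to the allylic CH stereocentre C6, which is the transposed form of a C5=C6 enone whose acetyl carbon becomes the C(CH3)2 carbon; in that form C5 is an enone α-carbon that phosphine addition at C6 turns into a nucleophile within reach of the C4 bromide.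
4. The acyclic precursor comes from a δ-lactone used as a temporary ring: C2 from (R)-3-methylglutaric half ester, C1 by anti alkylation of the lactone enolate, the aryl ether by Mitsunobu reaction at the lactone stage; C6 is set after the ring closure by axial conjugate addition.

Key step: step 9

Remark (numbering): C1 = quaternary ring carbon (CH3, CH2OAr), C2 = CH(CH3), C3 and C4 = CH2, C5 = ring carbon of C=C(CH3)2, C6 = CH bearing the side chain; Ar = 6,8-dimethoxy-2-oxo-2H-chromen-7-yl.
Remark (assumptions): the half ester, isofraxidin and the silyl-protected 3-bromopropanol are taken as purchasable; the E/Z geometry of the two tetrasubstituted enol derivatives is left open because both isomers give the same product after methylation.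

**Step 1**
Reactants: 1 methyl hydrogen (3R)-3-methylpentanedioate
Product: 3 (4R)-4-methyloxan-2-one, via hydroxy ester 2 (not isolated)
Conditions: BH3·SMe2, THF, 0 °C to rt; then TsOH (cat.), toluene, 60 °C
Reagents that add atoms: none
Why: Chemoselective borane reduction of the free carboxylic acid beside the methyl ester followed by acid-catalysed lactonisation should give the lactone, and the stereocentre (the future C2) is not touched.

**Step 2**
Reactants: 3 (4R)-4-methyloxan-2-one
Product: 5 (3R,4R)-3-(hydroxymethyl)-4-methyloxan-2-one, via lithium enolate 4 (not isolated)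
Conditions: LiN(iPr)2, THF, −78 °C; CH2O (gas), −78 to −40 °C
Reagents that add atoms: formaldehyde C=O
Why: Aldol hydroxymethylation of the lithium lactone enolate with monomeric formaldehyde should place CH2OH mainly trans to the C4 methyl group, and this centre becomes planar again in step 3 so either epimer serves.

**Step 3**
Reactants: 5 (3R,4R)-3-(hydroxymethyl)-4-methyloxan-2-one
Product: 7 (3S,4R)-3-(hydroxymethyl)-3,4-dimethyloxan-2-one, via dilithium alkoxide enolate 6 (not isolated)
Conditions: LiN(iPr)2 (2.2 equiv), THF–DMPU, −78 °C; CH3I, −78 to −30 °C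
Reagents that add atoms: iodomethane CI
Why: In this Fráter–Seebach-type dianion alkylation iodomethane should approach the cyclic enolate on the face opposite the neighbouring C4 methyl group, which sets the quaternary centre (future C1) with the new methyl trans to the C4 methyl.

**Step 4**
Reactants: 7 (3S,4R)-3-(hydroxymethyl)-3,4-dimethyloxan-2-one; 8 isofraxidin (7-hydroxy-6,8-dimethoxy-2H-chromen-2-one)
Product: 9 (3S,4R)-3-(ArOCH2)-3,4-dimethyloxan-2-one
Conditions: PPh3, DIAD, toluene (concentrated), 0 to 60 °C
Reagents that add atoms: none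
Why: Mitsunobu etherification of a primary neopentyl-type alcohol of the hydroxypivalate kind with the acidic phenol 8 should install the aryl ether before this carbon becomes more hindered, and no stereocentre is involved.

**Step 5**
Reactants: 9 (3S,4R)-3-(ArOCH2)-3,4-dimethyloxan-2-one
Product: 10 (2S,3R)-5-bromo-2-(ArOCH2)-2,3-dimethylpentanoic acid
Conditions: HBr (33% in AcOH), CH2Cl2, rt
Reagents that add atoms: hydrogen bromide Br
Why: Bromide should open the protonated δ-lactone by SN2 attack at the unhindered O–CH2 carbon (alkyl–oxygen lactone cleavage), while the coumarin lactone has no such site and the stereocentres are remote from the reacting carbon.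

**Step 6**
Reactants: 10 (2S,3R)-5-bromo-2-(ArOCH2)-2,3-dimethylpentanoic acid
Product: 11 (2R,3R)-5-bromo-2-(ArOCH2)-2,3-dimethylpentan-1-ol
Conditions: BH3·THF, THF, 0 °C to rt
Reagents that add atoms: none
Why: Borane reduces a carboxylic acid much faster than the coumarin lactone or the alkyl bromide (chemoselective acid reduction), so the neopentyl alcohol should form without change at any stereocentre.

**Step 7**
Reactants: 11 (2R,3R)-5-bromo-2-(ArOCH2)-2,3-dimethylpentan-1-ol
Product: 12 (2S,3R)-5-bromo-2-(ArOCH2)-2,3-dimethylpentanal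
Conditions: Dess–Martin periodinane, CH2Cl2, rt
Reagents that add atoms: none
Why: Dess–Martin oxidation of the primary alcohol under neutral conditions should give the aldehyde, which has no α-hydrogen and therefore cannot epimerise.

**Step 8**
Reactants: 12 (2S,3R)-5-bromo-2-(ArOCH2)-2,3-dimethylpentanal
Product: 13 (3E,5R,6R)-8-bromo-5-(ArOCH2)-5,6-dimethyloct-3-en-2-one
Conditions: Ph3P=CHC(O)CH3, toluene, 90 °C
Reagents that add atoms: 1-(triphenylphosphoranylidene)propan-2-one CC(=O)C=P(c1ccccc1)(c1ccccc1)c1ccccc1
Why: Wittig olefination with the stabilised acetonyl ylide should give the E enone selectively and tolerate the primary bromide and the coumarin, and no stereocentre is formed.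

**Step 9**
Reactants: 13 (3E,5R,6R)-8-bromo-5-(ArOCH2)-5,6-dimethyloct-3-en-2-one
Product: 15 (1R,6R)-3-acetyl-1-(ArOCH2)-1,6-dimethylcyclohex-2-ene, via phosphonium bromide 14 (not isolated)
Conditions: PMe3 (1.1 equiv), t-BuOH, rt; then K2CO3, MeCN, rt
Reagents that add atoms: none
Why: PMe3 adds reversibly to the enone β-carbon C6 to give a β-phosphonium enolate whose α-carbon C5 displaces bromide from C4 in an intramolecular SN2 reaction, and K2CO3 then deprotonates C5 of phosphonium salt 14 and expels PMe3 (E1cB) to restore the C5=C6 double bond. The closest known reaction type is the phosphine-mediated intramolecular Morita–Baylis–Hillman alkylation of ω-bromo enones, which gives 1-acylcyclohexenes from exactly this arrangement of enone and primary bromide. The cyclohexene is closed in the 6-exo-tet mode by C-alkylation of the enolate, helped by the fully substituted C1 in the tether (Thorpe–Ingold effect), whereas O-alkylation would need an eight-membered ring. No stereocentre of the product is made here: the two centres formed at C5 and C6 in 14 disappear in the elimination, C1 has no hydrogen and C2 is remote from any acidic position, so both keep their configuration. The selectivity needed is conjugate addition of the phosphine to the enone ahead of quaternisation at the CH2Br group or attack on the coumarin, which the small and strongly nucleophilic PMe3, the protic solvent that stabilises the zwitterion and the higher electrophilicity of the ketone-conjugated alkene should secure.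

**Step 10**
Reactants: 15 (1R,6R)-3-acetyl-1-(ArOCH2)-1,6-dimethylcyclohex-2-ene; 16 (3-bromopropoxy)(tert-butyl)dimethylsilane
Product: 18 (1R,2S,6R)-1-(ArOCH2)-2-[3-(tert-butyldimethylsilyloxy)propyl]-1,6-dimethyl-3-[1-(trimethylsilyloxy)ethylidene]cyclohexane, via Grignard reagent 17 (not isolated)
Conditions: 16, Mg, THF; then 15, CuBr·SMe2 (cat.), Me3SiCl, DMPU, THF, −78 °C
Reagents that add atoms: chlorotrimethylsilane C[Si](C)(C)Cl
Why: In this copper-catalysed conjugate addition with chlorosilane trapping the chain should add axially to C6 of the half-chair that keeps the C2 methyl equatorial and CH2OAr pseudoaxial, that is anti to CH2OAr and trans to the C2 methyl (the other face would require a syn-diaxial approach to that methyl), which sets C6 as in the target while the enolate is caught regiospecifically as the tetrasubstituted silyl enol ether and the enone reacts far faster than the coumarin.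

**Step 11**
Reactants: 18 (the trimethylsilyl enol ether of step 10)
Product: 19 (1R,2S,6R)-1-(ArOCH2)-2-[3-(tert-butyldimethylsilyloxy)propyl]-1,6-dimethyl-3-[1-(trifluoromethylsulfonyloxy)ethylidene]cyclohexane
Conditions: PhNTf2, CsF, DME, rt
Reagents that add atoms: N-phenylbis(trifluoromethanesulfonimide) O=S(=O)(N(c1ccccc1)S(=O)(=O)C(F)(F)F)C(F)(F)F
Why: Fluoride should cleave the trimethylsilyl enol ether to the cesium enolate without equilibration and PhNTf2 should triflate it on oxygen (enol triflate formation), so the double-bond position fixed in step 10 is kept and the primary silyl ether survives the sparingly soluble CsF.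

**Step 12**
Reactants: 19 (the enol triflate of step 11)
Product: 20 (1R,2R,6R)-1-(ArOCH2)-2-[3-(tert-butyldimethylsilyloxy)propyl]-1,6-dimethyl-3-(propan-2-ylidene)cyclohexane
Conditions: MeZnCl, Pd(PPh3)4 (cat.), THF, 55 °C
Reagents that add atoms: methylzinc chloride C[Zn]Cl
Why: Negishi coupling of the alkenyl triflate with MeZnCl should replace OTf by CH3, the E/Z composition of 19 being irrelevant because the alkene carbon then carries two identical methyl groups, and the organozinc reagent leaves the coumarin alone.

**Step 13**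
Reactants: 20 (the silyl ether of step 12)
Product: 21 7-{[(1R,2R,6R)-2-(3-hydroxypropyl)-1,6-dimethyl-3-(propan-2-ylidene)cyclohexyl]methoxy}-6,8-dimethoxy-2H-chromen-2-one
Conditions: HF·pyridine, THF, 0 °C to rt
Reagents that add atoms: none
Why: Fluoride-mediated cleavage of the primary silyl ether (standard desilylation) should free the alcohol under conditions that leave the tetrasubstituted alkene, the aryl ethers and the coumarin lactone intact.

**Compound list**

1 | methyl hydrogen (3R)-3-methylpentanedioate | COC(=O)C[C@H](C)CC(=O)O | starting material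
2 | methyl (3R)-5-hydroxy-3-methylpentanoate | COC(=O)C[C@H](C)CCO | intermediate
3 | (4R)-4-methyloxan-2-one | O=C1C[C@H](C)CCO1 | intermediate
4 | lithium (4R)-4-methyl-3,4-dihydro-2H-pyran-6-olate (lithium enolate of 3) | [Li+].[O-]C1=C[C@H](C)CCO1 | intermediate
5 | (3R,4R)-3-(hydroxymethyl)-4-methyloxan-2-one | OC[C@H]1[C@H](C)CCOC1=O | intermediate
6 | dilithium (4R)-4-methyl-5-(oxidomethyl)-3,4-dihydro-2H-pyran-6-olate (alkoxide enolate of 5) | [Li+].[Li+].[O-]CC1=C([O-])OCC[C@H]1C | intermediate
7 | (3S,4R)-3-(hydroxymethyl)-3,4-dimethyloxan-2-one | OC[C@]1(C)[C@H](C)CCOC1=O | intermediate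
8 | isofraxidin (7-hydroxy-6,8-dimethoxy-2H-chromen-2-one) | COc1cc2ccc(=O)oc2c(OC)c1O | starting material
9 | 7-{[(3S,4R)-3,4-dimethyl-2-oxooxan-3-yl]methoxy}-6,8-dimethoxy-2H-chromen-2-one | COc1cc2ccc(=O)oc2c(OC)c1OC[C@]1(C)[C@H](C)CCOC1=O | intermediate
10 | (2S,3R)-5-bromo-2-{[(6,8-dimethoxy-2-oxo-2H-chromen-7-yl)oxy]methyl}-2,3-dimethylpentanoic acid | COc1cc2ccc(=O)oc2c(OC)c1OC[C@](C(=O)O)(C)[C@H](C)CCBr | intermediate
11 | 7-{[(2R,3R)-5-bromo-2-(hydroxymethyl)-2,3-dimethylpentyl]oxy}-6,8-dimethoxy-2H-chromen-2-one | COc1cc2ccc(=O)oc2c(OC)c1OC[C@](CO)(C)[C@H](C)CCBr | intermediate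
12 | (2S,3R)-5-bromo-2-{[(6,8-dimethoxy-2-oxo-2H-chromen-7-yl)oxy]methyl}-2,3-dimethylpentanal | COc1cc2ccc(=O)oc2c(OC)c1OC[C@](C=O)(C)[C@H](C)CCBr | intermediate
13 | (3E,5R,6R)-8-bromo-5-{[(6,8-dimethoxy-2-oxo-2H-chromen-7-yl)oxy]methyl}-5,6-dimethyloct-3-en-2-one | COc1cc2ccc(=O)oc2c(OC)c1OC[C@](/C=C/C(C)=O)(C)[C@H](C)CCBr | intermediate
14 | [2-acetyl-6-(ArOCH2)-5,6-dimethylcyclohexyl]trimethylphosphonium bromide (methyl-bearing carbons configured as in 13; the P-bearing and acetyl-bearing carbons undefined) | COc1cc2ccc(=O)oc2c(OC)c1OC[C@]1(C)[C@H](C)CCC(C(C)=O)C1[P+](C)(C)C.[Br-] | intermediate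
15 | 7-{[(1R,6R)-3-acetyl-1,6-dimethylcyclohex-2-en-1-yl]methoxy}-6,8-dimethoxy-2H-chromen-2-one | COc1cc2ccc(=O)oc2c(OC)c1OC[C@]1(C)[C@H](C)CCC(C(C)=O)=C1 | intermediate
16 | (3-bromopropoxy)(tert-butyl)dimethylsilane | CC(C)(C)[Si](C)(C)OCCCBr | starting material
17 | [3-(tert-butyldimethylsilyloxy)propyl]magnesium bromide | CC(C)(C)[Si](C)(C)OCCC[Mg]Br | intermediate
18 | 7-{[(1R,2S,6R)-2-[3-(tert-butyldimethylsilyloxy)propyl]-1,6-dimethyl-3-[1-(trimethylsilyloxy)ethylidene]cyclohexyl]methoxy}-6,8-dimethoxy-2H-chromen-2-one (E/Z not defined) | COc1cc2ccc(=O)oc2c(OC)c1OC[C@]1(C)[C@H](C)CCC(=C(C)O[Si](C)(C)C)[C@H]1CCCO[Si](C)(C)C(C)(C)C | intermediate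
19 | 1-[(2S,3R,4R)-3-(ArOCH2)-2-[3-(tert-butyldimethylsilyloxy)propyl]-3,4-dimethylcyclohexylidene]ethyl trifluoromethanesulfonate (E/Z not defined) | COc1cc2ccc(=O)oc2c(OC)c1OC[C@]1(C)[C@H](C)CCC(=C(C)OS(=O)(=O)C(F)(F)F)[C@H]1CCCO[Si](C)(C)C(C)(C)C | intermediate
20 | 7-{[(1R,2R,6R)-2-[3-(tert-butyldimethylsilyloxy)propyl]-1,6-dimethyl-3-(propan-2-ylidene)cyclohexyl]methoxy}-6,8-dimethoxy-2H-chromen-2-one | COc1cc2ccc(=O)oc2c(OC)c1OC[C@]1(C)[C@H](C)CCC(=C(C)C)[C@H]1CCCO[Si](C)(C)C(C)(C)C | intermediate
21 | 7-{[(1R,2R,6R)-2-(3-hydroxypropyl)-1,6-dimethyl-3-(propan-2-ylidene)cyclohexyl]methoxy}-6,8-dimethoxy-2H-chromen-2-one | COc1cc2ccc(=O)oc2c(OC)c1OC[C@]1(C)[C@H](C)CCC(=C(C)C)[C@H]1CCCO | target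

**Step count and risks**

Total steps: 13. Longest linear sequence: 13 steps (1 to 21).

Steps most likely to fail:

1. Step 9. The phosphine may add too slowly to the β-carbon next to the quaternary centre, so that quaternisation of the phosphine at the primary bromide or intermolecular alkylation takes over. Fallback: starting from aldehyde 12, a Wittig reaction with Ph3P=C(Br)C(O)CH3 should give (3Z,5R,6R)-3,8-dibromo-5-(ArOCH2)-5,6-dimethyloct-3-en-2-one F1. An intramolecular nickel-catalysed reductive cross-electrophile coupling of its alkenyl and alkyl C–Br bonds (NiBr2(CH3OCH2CH2OCH3), 4,4'-di-tert-butyl-2,2'-bipyridine, Mn, NaI, DMA) would then form the same C4–C5 bond and rejoin the route at enone 15.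

2. Step 10. Loss of chemoselectivity or of conversion: competing addition of the organometallic reagent to the coumarin, or sluggish addition at the hindered C6. Fallback: from 15 and 16, a nickel-catalysed reductive conjugate addition of the alkyl bromide (NiCl2(CH3OCH2CH2OCH3), 2,2':6',2''-terpyridine, Mn, Et3SiCl, DMF) engages only the enone through a silyloxyallyl nickel intermediate and needs no Grignard reagent. It should give the triethylsilyl enol ether F2, which with CsF and PhNTf2 rejoins the route at triflate 19.

3. Step 4. Slow substitution at the neopentyl carbon, so that the activated alcohol is diverted to alkylation of the hydrazide or simply returned. Fallback: from 7, triflation (Tf2O, pyridine, CH2Cl2, −20 °C) should give [(3S,4R)-3,4-dimethyl-2-oxooxan-3-yl]methyl trifluoromethanesulfonate F3, which is displaced by the cesium phenoxide of 8 (Cs2CO3, DMF, 40 °C) to rejoin the route at 9.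

**Further compounds**

F1 | step 9 | (3Z,5R,6R)-3,8-dibromo-5-{[(6,8-dimethoxy-2-oxo-2H-chromen-7-yl)oxy]methyl}-5,6-dimethyloct-3-en-2-one | COc1cc2ccc(=O)oc2c(OC)c1OC[C@](/C=C(\Br)C(C)=O)(C)[C@H](C)CCBr
F2 | step 10 | 7-{[(1R,2S,6R)-2-[3-(tert-butyldimethylsilyloxy)propyl]-1,6-dimethyl-3-[1-(triethylsilyloxy)ethylidene]cyclohexyl]methoxy}-6,8-dimethoxy-2H-chromen-2-one (E/Z not defined) | COc1cc2ccc(=O)oc2c(OC)c1OC[C@]1(C)[C@H](C)CCC(=C(C)O[Si](CC)(CC)CC)[C@H]1CCCO[Si](C)(C)C(C)(C)C
F3 | step 4 | [(3S,4R)-3,4-dimethyl-2-oxooxan-3-yl]methyl trifluoromethanesulfonate | FC(F)(F)S(=O)(=O)OC[C@]1(C)[C@H](C)CCOC1=O
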